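The ratio of complex with one exchanged at its highest reading to incoming ligand charged stands at 0.331 per equivalent in the north-west run (31.4% at 2.50 h from 0.95 equiv), and the bench rule is that, with starting complex and leaving ligand held as charged here, this peak grows in step with the charge of incoming ligand.

| setting | north-west | north | west | alder | larch |
|---|---|---|---|---|---|
| starting complex | 0.021 M | 0.021 M | 0.021 M | 0.021 M | 0.021 M |
| incoming ligand | 0.95 equiv | 1.5 equiv | 2.1 equiv | 0.800 equiv | 2.50 equiv |
| leaving ligand | 0.50 equiv | 0.50 equiv | 0.50 equiv | 0.500 equiv | 0.500 equiv |
| remark | run made earlier | run made earlier | run made earlier |  |  |
| time |  |  |  | 25 h | 25 h |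

| run | time / h | complex with one exchanged / % | starting complex / % |
|---|---|---|---|
| north-west | 1.00 | 26.9 | 51.8 |
| north-west | 2.50 | 31.4 | 22.2 |
| north-west | 5.00 | 29.0 | 6.6 |
| north-west | 12.0 | 27.1 | 1.2 |
| north | 1.50 | 42.8 | 21.1 |
| north | 4.00 | 43.7 | 3.0 |
| north | 8.00 | 39.7 | 0.4 |
| north | 12.0 | 36.2 | 0 |
| west | 1.00 | 50.8 | 23.3 |
| west | 2.50 | 53.7 | 3.1 |
| west | 5.00 | 49.6 | 0 |
| west | 12.0 | 37.4 | 0 |

(each reading ± 0.5 percentage points)

- in percentages every species weighs as the starting complex in it: one side product counts as two
- for leaving ligand the crystals are counted in
- as a solid, counted per litre of solution: crystals
- what was read earlier has a scatter of 0.5 percentage points, one standard deviation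
- what may be going on: starting complex + incoming ligand -> leaving ligand + complex with one exchanged; complex with one exchanged + incoming ligand -> leaving ligand + complex with two exchanged; complex with two exchanged + incoming ligand -> leaving ligand + complex with three exchanged; starting complex + complex with one exchanged -> side product; crystals <-> leaving ligand

- which of these holds the largest part of the starting complex at the end of alder (complex with three exchanged / starting complex / complex with one exchanged / complex with two exchanged)
- which of these holds the largest part of the starting complex at the end of larch (complex with three exchanged / starting complex / complex with one exchanged / complex with two exchanged)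
- amount of complex with one exchanged at the end of alder, in percent of the starting complex charged

The rule has a ground in the scheme. Starting complex stands as a factor in both the step that makes complex with one exchanged and the side step that consumes it. With the second exchange left out of the reckoning, the crossing, where making equals loss, falls at a fixed ratio of that complex to incoming ligand, a selectivity factor of the two steps, and every share up to the crossing scales with the charge. The north-west run had consumed 77.8% of its starting complex at that reading, so the border of the rule, itself a reading with its scatter, is the ratio 1.22 equivalents, the border charge, at which by this reckoning the part of the starting complex consumed at the crossing reaches the whole charge. Above it the rule overshoots: west, beyond the border, reads 53.7% where the rule says 69.4%.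

Alder lies below the border, so by this reckoning it peaks near 26.4% with 34.5% of its starting complex still present, and the side step can go on consuming complex with one exchanged after that peak. Between its readings at 2.50 h and 12.0 h the north-west run lost 0.205 of a point of complex with one exchanged per point of starting complex, and the same loss in alder gives an estimate of about 19.4%.

The forecast names complex with one exchanged as the largest holder for alder and complex with two exchanged for larch and gives 19% of complex with one exchanged for alder, saying “The third step is unobserved, so I assume it is slow”.

At 25 h alder holds 19.7% of complex with one exchanged, and larch holds 42.0% of complex with three exchanged.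

    starting complex + incoming ligand → leaving ligand + complex with one exchanged (k = 0.00950 M⁻¹ s⁻¹)
    complex with one exchanged + incoming ligand → leaving ligand + complex with two exchanged (k = 5.00 × 10⁻⁴ M⁻¹ s⁻¹)
    complex with two exchanged + incoming ligand → leaving ligand + complex with three exchanged (k = 0.0170 M⁻¹ s⁻¹)
    starting complex + complex with one exchanged → side product (k = 0.0110 M⁻¹ s⁻¹)
    crystals ⇌ leaving ligand, rate k5*(cs5 - [leaving ligand]) while solid is left; crystals form when [leaving ligand] > cs5 (solubility = 2.10 mM, k = 0.0280 s⁻¹)

In alder complex with one exchanged is made 4.22 times as fast as it is used at 0.306 h and 0.0376 times as fast at 25.0 h, so the crossing lies inside the run. The neighbour of alder charged with 2.00 equiv of incoming ligand stands at 1.64 times the border charge, where the reckoning has the starting complex consumed before the crossing, and at 25.0 h that neighbour holds 0% of starting complex, 27.3% of complex with one exchanged, 30.8% of complex with three exchanged and 41.1% of side product, against 76.5% of side product in alder.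

(The earlier runs and the new flask were computed on assumed constants; scatter was added.)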